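**Retrosynthetic overview** (locants: C1 = lactone C=O, C2–C8 = ring carbons, O9 = ring oxygen)
1. Target ⇒ (7S)-hydroxy lactone + (R)-4-silyloxydec-2-ynoic acid. The C7–O ester bond is made with inversion (Mitsunobu), then alkyne → (Z)-alkene, then loss of four silyl groups.
2. Hydroxy lactone ⇒ nine-membered keto lactone ⇒ cyclohexanone β-keto ester. C7–C8 forms by 5-exo attack of a 1-(acyloxy)ethyl radical (C8) on the ring ketone (C7), and the C2–C7 bond of the resulting 6/5 bicycle breaks at once (three-atom ring expansion, 6 → 9).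
3. Enabling feature: in the oxonane ring, C2–C7 are six contiguous carbons that end in the lactone α-carbon C2 and the oxygen-bearing C7. Tied C2 to C7 they are a cyclohexanone, the other three ring atoms (C1, O9, C8) are its ester arm, and the C1 carbonyl stabilises the C2 radical left by the scission.
4. β-Keto ester ⇒ trisilyloxy cyclohexanone (C-carboxylation with a lactate-derived reagent, C-methylation) ⇒ (R)-carvone. The α′-methyl becomes the C6 methyl, the enone becomes the all-trans C3–C5 triol (epoxidation, hydride, water), and the isopropenyl group becomes the C7 ketone.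
5. Ring order: cyclohexane (bought with carvone) → transient γ-lactone ring (closed by C7–C8) → nine-membered lactone (opened out of the bicycle in the same step).

Key step: step 13

Remark: the lactone locants are kept for the same atoms in all earlier intermediates. The lactate carbon becomes a planar radical in the key step, so the cheap (S)-lactate is assumed only to keep its derivatives single diastereomers.

Step 1
Reactants: 1 (R)-(−)-carvone
Product: 3 (5R,6S)-2,6-dimethyl-5-(prop-1-en-2-yl)cyclohex-2-en-1-one, via lithium dienolate 2 (not isolated)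
Conditions: LDA, THF, −78 °C; MeI, −78 → 0 °C
Reagents that add atoms: methyl iodide, CI
Why: Kinetic α′-deprotonation of the enone and SN2 methylation of the dienolate (enolate alkylation) should place the methyl group (later on C6) anti to the neighbouring isopropenyl group, and this centre is re-equilibrated in step 7 in any case.

Step 2
Reactants: 3 (5R,6S)-6-methylcarvone
Product: 4 (1R,3S,4R,6R)-1,3-dimethyl-4-(prop-1-en-2-yl)-7-oxabicyclo[4.1.0]heptan-2-one
Conditions: 30 % H2O2, NaOH (catalytic), MeOH, 0 °C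
Reagents that add atoms: hydrogen peroxide, OO
Why: Weitz–Scheffer nucleophilic epoxidation touches only the electron-poor enone double bond, and axial attack of hydroperoxide on the β-carbon anti to the equatorial isopropenyl group sets the C3–O bond and places the oxirane trans to that group.

Step 3
Reactants: 4 epoxy ketone
Product: 5 (1S,2S,3S,4R,6R)-1,3-dimethyl-4-(prop-1-en-2-yl)-7-oxabicyclo[4.1.0]heptan-2-ol
Conditions: L-Selectride, THF, −78 °C; AcOH
Reagents that add atoms: none
Why: The bulky trialkylborohydride attacks the ketone along the equatorial trajectory and anti to the oxirane oxygen (Felkin–Anh-type 1,2-induction), which should give the axial C5 alcohol cis to the oxirane.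

Step 4
Reactants: 5 epoxy alcohol
Product: 6 (1R,2S,3S,4S,5R)-2,4-dimethyl-5-(prop-1-en-2-yl)cyclohexane-1,2,3-triol
Conditions: HClO4 (catalytic), THF–H2O, 0 °C → rt
Reagents that add atoms: water, O
Why: In this acid-catalysed epoxide hydrolysis water opens the oxirane at the tertiary carbon C4 with inversion, the position favoured both by charge stabilisation and by the Fürst–Plattner trans-diaxial rule in the chair anchored by the equatorial isopropenyl group, so that the all-trans C3/C4/C5 triol results.

Step 5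
Reactants: 6 triol
Product: 7 (1S,2S,3S,4R,6R)-1,3-dimethyl-4-(prop-1-en-2-yl)-2,6-bis(triethylsilyloxy)cyclohexan-1-ol
Conditions: TESCl, imidazole, DMF, 0 °C → rt
Reagents that add atoms: chlorotriethylsilane, CC[Si](CC)(CC)Cl
Why: Silyl chloride/imidazole silylation takes the two secondary hydroxyl groups and leaves the tertiary one free for steric reasons.

Step 6
Reactants: 7 bis-silyl ether
Product: 10 (2R,3S,4S,5R)-4-hydroxy-2,4-dimethyl-3,5-bis(triethylsilyloxy)cyclohexan-1-one, via methoxy hydroperoxide 8 (not isolated), via TEMPO adduct 9 (not isolated)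
Conditions: O3, CH2Cl2–MeOH, −78 °C; FeSO4·7H2O, TEMPO, −78 °C → rt; mCPBA, 0 °C → rt
Reagents that add atoms: TEMPO, CC1(C)CCCC(C)(C)N1[O]
Why: In this oxodealkenylation, ozonolysis in methanol gives the α-methoxy hydroperoxide, Fe(II) turns it into an alkoxy radical that loses methyl acetate by β-scission, TEMPO traps the ring radical and peracid oxidation of the alkoxyamine gives the C7 ketone, so that the auxiliary stereocentre disappears.

Step 7
Reactants: 10 hydroxy ketone (6-epimer)
Product: 11 (2S,3S,4S,5R)-4-hydroxy-2,4-dimethyl-3,5-bis(triethylsilyloxy)cyclohexan-1-one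
Conditions: DBU (catalytic), CH2Cl2, rt
Reagents that add atoms: none
Why: Base-catalysed epimerisation through the enolate should move the C6 methyl group trans to the C5 silyloxy group, into the chair with all three oxygen substituents equatorial, because the other epimer must keep either two silyloxy groups or two methyl groups 1,3-diaxial.

Step 8
Reactants: 11 hydroxy ketone
Product: 12 (2S,3S,4S,5R)-2,4-dimethyl-3,4,5-tris(triethylsilyloxy)cyclohexan-1-one
Conditions: TESOTf, 2,6-lutidine, CH2Cl2, −78 → 0 °C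
Reagents that add atoms: triethylsilyl triflate, CC[Si](CC)(CC)OS(=O)(=O)C(F)(F)F
Why: The more reactive silyl triflate with a hindered pyridine base silylates the tertiary alcohol without enolising the ketone.

Step 9
Reactants: 13 benzyl (S)-lactate
Product: 14 benzyl (S)-2-[(1H-imidazole-1-carbonyl)oxy]propanoate
Conditions: CDI, CH2Cl2, rt
Reagents that add atoms: 1,1′-carbonyldiimidazole, O=C(n1ccnc1)n1ccnc1
Why: Acyl transfer from carbonyldiimidazole to the secondary alcohol gives the imidazole carbamate without touching the lactate stereocentre.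

Step 10
Reactants: 12 trisilyloxy ketone; 14 imidazole carbamate
Product: 16 (S)-1-(benzyloxy)-1-oxopropan-2-yl (3S,4S,5R,6R)-3,5-dimethyl-2-oxo-4,5,6-tris(triethylsilyloxy)cyclohexane-1-carboxylate (keto/enol mixture at C2), via lithium enolate 15 (not isolated)
Conditions: LiHMDS, THF, −78 °C; BF3·OEt2, then 14, −78 °C; AcOH
Reagents that add atoms: none
Why: Kinetic deprotonation at the less substituted α-carbon C2 and C-acylation of the lithium enolate by the BF3-activated alkyl imidazole-1-carboxylate (Mander-type C-carboxylation) give the β-keto ester, whose C2 configuration is irrelevant at this stage.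

Step 11
Reactants: 16 β-keto ester
Product: 17 (S)-1-(benzyloxy)-1-oxopropan-2-yl (1S,3S,4S,5R,6R)-1,3,5-trimethyl-2-oxo-4,5,6-tris(triethylsilyloxy)cyclohexane-1-carboxylate
Conditions: K2CO3, MeI, acetone, rt
Reagents that add atoms: methyl iodide, CI
Why: In this C-alkylation of a β-keto ester enolate methyl iodide should enter on the face opposite to the vicinal C3 silyloxy group and to the axial C4 methyl group, which leaves the ester arm cis to the C3 and C5 oxygen atoms.

Step 12
Reactants: 17 quaternary β-keto ester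
Product: 18 (S)-2-{[(1S,3S,4S,5R,6R)-1,3,5-trimethyl-2-oxo-4,5,6-tris(triethylsilyloxy)cyclohexane-1-carbonyl]oxy}propanoic acid
Conditions: H2 (1 atm), Pd/C, EtOAc, rt
Reagents that add atoms: none
Why: Hydrogenolysis cleaves only the benzyl ester because no other reducible group is present.

Step 13
Reactants: 18 O-acyl lactic acid
Product: 23 (3S,4R,5R,6S,7S,9S)-3,5,7,9-tetramethyl-4,5,6-tris(triethylsilyloxy)oxonane-2,8-dione, via 1-(acyloxy)ethyl radical 19 (not isolated), via bicyclic alkoxy radical 20 (not isolated), via ring-expanded C2 radical 21 (not isolated), via lactone enolate 22 (not isolated)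
Conditions: [Ir(dF(CF3)ppy)2(dtbbpy)]PF6 (2 mol %), 2,4,6-collidine, MeCN–H2O 10:1 (5 mM), blue LEDs, 45 °C, Ar
Reagents that add atoms: none
Why: Proposed new method: the excited Ir(III) photocatalyst oxidises the carboxylate of 18, loss of CO2 leaves the nucleophilic 1-(acyloxy)ethyl radical 19 (C8), this adds to the carbon of the ring ketone (C7), the bicyclic alkoxy radical 20 breaks its C2–C7 bond to the tertiary, lactone-stabilised radical 21, and Ir(II) reduces 21 to the enolate 22, which water protonates, so that the cycle is redox-neutral and only CO2 is lost. The closest known reaction types are the Dowd–Beckwith three-carbon ring expansion of 2-(3-halopropyl) β-keto esters and the photoredox decarboxylative Giese reaction of α-oxy acids, and the new element is a tether that runs through the ester oxygen, so that a lactone instead of a carbocycle is expanded out of the ring. Rings: the five-membered lactone ring closes 5-exo-trig on the C=O group and lives only in 20, and the nine-membered ring arises from the 6/5 bicycle by β-scission of the shared bond (6 → 9). C8 is controlled by the quaternary centre C2, since the ester arm reaches only the ketone face on which it stands (cis-fused bicycle) and the C8 methyl group takes the convex side, cis to the alkoxy oxygen, which corresponds to 8S; C2 is re-made under 1,3-allylic strain from C3, with C3–H in the enolate plane and the proton arriving from the ring periphery, anti to C4, which corresponds to 2S (2,3-anti). The step needs addition to C=O to win over 1,5-hydrogen transfer from C3–H and over early quenching, and scission of C2–C7 to win over scission of C6–C7 and over the reverse reaction: no hydrogen-atom donor is present, so that the radical can wait for the minor s-cis ester rotamer, the addition is polarity-matched, and only C2–C7 cleavage gives an ester-stabilised tertiary radical and removes the 1,3-diaxial contact between the ester arm and the C4 methyl group. Water as co-solvent should protonate 22 faster than it can close back by transannular aldol addition.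

Step 14
Reactants: 23 keto lactone
Product: 24 (3S,4R,5R,6S,7R,8S,9S)-8-hydroxy-3,5,7,9-tetramethyl-4,5,6-tris(triethylsilyloxy)oxonan-2-one (the 7S alcohol in lactone locants)
Conditions: L-Selectride, THF, −78 °C; AcOH, −78 °C
Reagents that add atoms: none
Why: Peripheral Felkin–Anh attack of the bulky hydride, anti to the two ring bonds C8–O9 and C6–C5 that stand perpendicular to the carbonyl plane, should give the (7S)-alcohol, and the lactone is not reduced at this temperature.

Step 15
Reactants: 25 heptanoyl chloride; 26 ethynyltrimethylsilane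
Product: 27 1-(trimethylsilyl)non-1-yn-3-one
Conditions: PdCl2(PPh3)2, CuI (both catalytic), Et3N, THF, rt
Reagents that add atoms: none
Why: This is an acyl Sonogashira coupling of an acid chloride with a terminal alkyne.

Step 16
Reactants: 27 ynone
Product: 28 (R)-1-(trimethylsilyl)non-1-yn-3-ol
Conditions: RuCl[(R,R)-TsDPEN](p-cymene), KOH (both catalytic), i-PrOH, rt
Reagents that add atoms: none
Why: In the Noyori asymmetric transfer hydrogenation of an alkynyl ketone the (R,R)-catalyst distinguishes the alkynyl from the alkyl flank and should deliver the (R)-propargylic alcohol.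

Step 17
Reactants: 28 propargylic alcohol
Product: 29 (R)-triethyl{[1-(trimethylsilyl)non-1-yn-3-yl]oxy}silane
Conditions: TESCl, imidazole, CH2Cl2, 0 °C
Reagents that add atoms: chlorotriethylsilane, CC[Si](CC)(CC)Cl
Why: Standard silylation protects the secondary alcohol without touching its stereocentre.

Step 18
Reactants: 29 silyl ether
Product: 31 (R)-4-(triethylsilyloxy)dec-2-ynoic acid, via lithium acetylide 30 (not isolated)
Conditions: MeLi·LiBr, THF, 0 °C; CO2, −78 → 0 °C; cold dilute HCl
Reagents that add atoms: carbon dioxide, O=C=O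
Why: Methyllithium attacks the alkynylsilane at silicon and releases the lithium acetylide, which is carboxylated by carbon dioxide.

Step 19
Reactants: 24 (7S)-alcohol; 31 ynoic acid
Product: 32 (3S,4R,5R,6S,7R,8R,9S)-3,5,7,9-tetramethyl-2-oxo-4,5,6-tris(triethylsilyloxy)oxonan-8-yl (R)-4-(triethylsilyloxy)dec-2-ynoate
Conditions: PPh3, DIAD (betaine pre-formed), toluene, 0 °C → rt
Reagents that add atoms: none
Why: In the Mitsunobu esterification the strongly acidic ynoic acid displaces the activated C7–O bond by SN2 inversion, which turns the (7S)-alcohol into the (7R)-ester.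

Step 20
Reactants: 32 ynoate
Product: 33 (3S,4R,5R,6S,7R,8R,9S)-3,5,7,9-tetramethyl-2-oxo-4,5,6-tris(triethylsilyloxy)oxonan-8-yl (R,Z)-4-(triethylsilyloxy)dec-2-enoate
Conditions: H2 (1 atm), Lindlar catalyst, quinoline, EtOAc, rt
Reagents that add atoms: none
Why: Lindlar semihydrogenation adds hydrogen syn to the alkyne and stops at the (Z)-enoate.

Step 21
Reactants: 33 tetrasilyl ether
Product: 34 (3S,4R,5R,6S,7S,8R,9S)-4,5,6-trihydroxy-3,5,7,9-tetramethyl-2-oxooxonan-8-yl (R,Z)-4-hydroxydec-2-enoate (target CNP0263389.1)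
Conditions: HF·pyridine, pyridine, THF, 0 °C
Reagents that add atoms: none
Why: Buffered HF·pyridine cleaves all four triethylsilyl ethers under weakly acidic conditions that should leave both esters and the (Z)-alkene untouched.

**Compound list**
1 | (R)-(−)-carvone | CC(=C)[C@H]1CC(=O)C(C)=CC1 | starting material
2 | lithium dienolate of 1 | CC(=C)[C@H]1C=C([O-])C(C)=CC1.[Li+] | intermediate
3 | (5R,6S)-2,6-dimethyl-5-(prop-1-en-2-yl)cyclohex-2-en-1-one | CC(=C)[C@H]1[C@H](C)C(=O)C(C)=CC1 | intermediate
4 | (1R,3S,4R,6R)-1,3-dimethyl-4-(prop-1-en-2-yl)-7-oxabicyclo[4.1.0]heptan-2-one | CC(=C)[C@H]1[C@H](C)C(=O)[C@]2(C)O[C@@H]2C1 | intermediate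
5 | (1S,2S,3S,4R,6R)-1,3-dimethyl-4-(prop-1-en-2-yl)-7-oxabicyclo[4.1.0]heptan-2-ol | CC(=C)[C@H]1[C@H](C)[C@H](O)[C@]2(C)O[C@@H]2C1 | intermediate
6 | (1R,2S,3S,4S,5R)-2,4-dimethyl-5-(prop-1-en-2-yl)cyclohexane-1,2,3-triol | CC(=C)[C@H]1[C@H](C)[C@H](O)[C@@](C)(O)[C@H](O)C1 | intermediate
7 | (1S,2S,3S,4R,6R)-1,3-dimethyl-4-(prop-1-en-2-yl)-2,6-bis(triethylsilyloxy)cyclohexan-1-ol | CC(=C)[C@H]1[C@H](C)[C@H](O[Si](CC)(CC)CC)[C@@](C)(O)[C@H](O[Si](CC)(CC)CC)C1 | intermediate
8 | α-methoxy hydroperoxide from 7 (acetal carbon undefined) | COC(C)(OO)[C@H]1[C@H](C)[C@H](O[Si](CC)(CC)CC)[C@@](C)(O)[C@H](O[Si](CC)(CC)CC)C1 | intermediate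
9 | C7 alkoxyamine (TEMPO adduct, C7 undefined) | CC1(C)CCCC(C)(C)N1OC2[C@H](C)[C@H](O[Si](CC)(CC)CC)[C@@](C)(O)[C@H](O[Si](CC)(CC)CC)C2 | intermediate
10 | (2R,3S,4S,5R)-4-hydroxy-2,4-dimethyl-3,5-bis(triethylsilyloxy)cyclohexan-1-one | O=C1[C@H](C)[C@H](O[Si](CC)(CC)CC)[C@@](C)(O)[C@H](O[Si](CC)(CC)CC)C1 | intermediate
11 | (2S,3S,4S,5R)-4-hydroxy-2,4-dimethyl-3,5-bis(triethylsilyloxy)cyclohexan-1-one | O=C1[C@@H](C)[C@H](O[Si](CC)(CC)CC)[C@@](C)(O)[C@H](O[Si](CC)(CC)CC)C1 | intermediate
12 | (2S,3S,4S,5R)-2,4-dimethyl-3,4,5-tris(triethylsilyloxy)cyclohexan-1-one | O=C1[C@@H](C)[C@H](O[Si](CC)(CC)CC)[C@@](C)(O[Si](CC)(CC)CC)[C@H](O[Si](CC)(CC)CC)C1 | intermediate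
13 | benzyl (S)-lactate | C[C@H](O)C(=O)OCc1ccccc1 | starting material
14 | benzyl (S)-2-[(1H-imidazole-1-carbonyl)oxy]propanoate | C[C@H](OC(=O)n1ccnc1)C(=O)OCc1ccccc1 | intermediate
15 | lithium enolate of 12 (C2=C7) | [Li+].[O-]C=1[C@@H](C)[C@H](O[Si](CC)(CC)CC)[C@@](C)(O[Si](CC)(CC)CC)[C@H](O[Si](CC)(CC)CC)C=1 | intermediate
16 | lactate β-keto ester, C2–H (C2 undefined) | O=C1[C@@H](C)[C@H](O[Si](CC)(CC)CC)[C@@](C)(O[Si](CC)(CC)CC)[C@H](O[Si](CC)(CC)CC)C1C(=O)O[C@@H](C)C(=O)OCc1ccccc1 | intermediate
17 | lactate β-keto ester, C2 quaternary (1S,3S,4S,5R,6R) | O=C1[C@@H](C)[C@H](O[Si](CC)(CC)CC)[C@@](C)(O[Si](CC)(CC)CC)[C@H](O[Si](CC)(CC)CC)[C@]1(C)C(=O)O[C@@H](C)C(=O)OCc1ccccc1 | intermediate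
18 | O-acyl (S)-lactic acid | O=C1[C@@H](C)[C@H](O[Si](CC)(CC)CC)[C@@](C)(O[Si](CC)(CC)CC)[C@H](O[Si](CC)(CC)CC)[C@]1(C)C(=O)O[C@@H](C)C(=O)O | intermediate
19 | 1-(acyloxy)ethyl radical (C8) | O=C1[C@@H](C)[C@H](O[Si](CC)(CC)CC)[C@@](C)(O[Si](CC)(CC)CC)[C@H](O[Si](CC)(CC)CC)[C@]1(C)C(=O)O[CH]C | intermediate
20 | bicyclic alkoxy radical (cis-fused γ-lactone, C8 methyl cis to O radical) | [O][C@@]12[C@@H](C)[C@H](O[Si](CC)(CC)CC)[C@@](C)(O[Si](CC)(CC)CC)[C@H](O[Si](CC)(CC)CC)[C@]1(C)C(=O)O[C@H]2C | intermediate
21 | ring-expanded C2 radical | O=C1[C@@H](C)[C@H](O[Si](CC)(CC)CC)[C@@](C)(O[Si](CC)(CC)CC)[C@H](O[Si](CC)(CC)CC)[C](C)C(=O)O[C@H]1C | intermediate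
22 | nine-membered lactone enolate | O=C1[C@@H](C)[C@H](O[Si](CC)(CC)CC)[C@@](C)(O[Si](CC)(CC)CC)[C@H](O[Si](CC)(CC)CC)C(C)=C([O-])O[C@H]1C | intermediate
23 | (3S,4R,5R,6S,7S,9S)-3,5,7,9-tetramethyl-4,5,6-tris(triethylsilyloxy)oxonane-2,8-dione | O=C1[C@@H](C)[C@H](O[Si](CC)(CC)CC)[C@@](C)(O[Si](CC)(CC)CC)[C@H](O[Si](CC)(CC)CC)[C@H](C)C(=O)O[C@H]1C | intermediate
24 | (3S,4R,5R,6S,7R,8S,9S)-8-hydroxy-3,5,7,9-tetramethyl-4,5,6-tris(triethylsilyloxy)oxonan-2-one | O[C@H]1[C@@H](C)[C@H](O[Si](CC)(CC)CC)[C@@](C)(O[Si](CC)(CC)CC)[C@H](O[Si](CC)(CC)CC)[C@H](C)C(=O)O[C@H]1C | intermediate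
25 | heptanoyl chloride | CCCCCCC(=O)Cl | starting material
26 | ethynyltrimethylsilane | C#C[Si](C)(C)C | starting material
27 | 1-(trimethylsilyl)non-1-yn-3-one | CCCCCCC(=O)C#C[Si](C)(C)C | intermediate
28 | (R)-1-(trimethylsilyl)non-1-yn-3-ol | CCCCCC[C@@H](O)C#C[Si](C)(C)C | intermediate
29 | (R)-triethyl{[1-(trimethylsilyl)non-1-yn-3-yl]oxy}silane | CCCCCC[C@@H](O[Si](CC)(CC)CC)C#C[Si](C)(C)C | intermediate
30 | lithium (R)-3-(triethylsilyloxy)non-1-yn-1-ide | CCCCCC[C@@H](O[Si](CC)(CC)CC)C#[C-].[Li+] | intermediate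
31 | (R)-4-(triethylsilyloxy)dec-2-ynoic acid | CCCCCC[C@@H](O[Si](CC)(CC)CC)C#CC(=O)O | intermediate
32 | (7R)-lactone C7 (R)-4-(triethylsilyloxy)dec-2-ynoate | CCCCCC[C@@H](O[Si](CC)(CC)CC)C#CC(=O)O[C@@H]1[C@@H](C)[C@H](O[Si](CC)(CC)CC)[C@@](C)(O[Si](CC)(CC)CC)[C@H](O[Si](CC)(CC)CC)[C@H](C)C(=O)O[C@H]1C | intermediate
33 | (7R)-lactone C7 (R,Z)-4-(triethylsilyloxy)dec-2-enoate | CCCCCC[C@@H](O[Si](CC)(CC)CC)/C=C\C(=O)O[C@@H]1[C@@H](C)[C@H](O[Si](CC)(CC)CC)[C@@](C)(O[Si](CC)(CC)CC)[C@H](O[Si](CC)(CC)CC)[C@H](C)C(=O)O[C@H]1C | intermediate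
34 | CNP0263389.1 | CCCCCC[C@@H](O)/C=C\C(=O)O[C@@H]1[C@@H](C)[C@H](O)[C@@](C)(O)[C@H](O)[C@H](C)C(=O)O[C@H]1C | target

Total step count: 21. Longest linear sequence: 16 steps (1–8, 10–14, 19–21).

**Steps most likely to fail**

1. Step 13 (Proposed new method).
   - What may go wrong: the C8 radical may be lost by 1,5-hydrogen transfer from C3–H, or by hydrogen abstraction from the solvent, before the minor s-cis ester rotamer can cyclise. The enolate may also close back by transannular aldol addition.
   - Fallback (known reactions only; ring closure and ring opening become separate operations): it sets out from 18. Visible-light decarboxylative bromination (same Ir photocatalyst, diethyl bromomalonate, Cs2CO3, PhCl) traps the radical as the 1-bromoethyl ester F1. A SmI2-mediated intramolecular Barbier reaction (THF, −78 °C) forms C7–C8 by the polar route and gives the bicyclic hydroxy lactone F2. Suárez alkoxy-radical fragmentation (PhI(OAc)2, I2, hν, cyclohexane) cleaves C2–C7 and gives the 2-iodo keto lactone F3. Bu3SnH, Et3B/air, toluene, −78 °C then replaces iodine by hydrogen (hydrogen-atom transfer anti to C4) and comes back to the route at 23.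

2. Step 19.
   - What may go wrong: elimination towards C6 or C8, or no displacement at all, at a carbinol flanked by two branched carbons. The phosphine may also add to the electron-poor alkyne.
   - Fallback (inversion and acylation are separated, with a small nucleophile and a better leaving group): it sets out from 24. Tf2O and pyridine give the C7 triflate F4. Bu4NNO2 in toluene (Lattrell–Dax inversion, nitrite ester hydrolysed on work-up) gives the (7R)-alcohol F5. Shiina esterification of F5 with 31 (MNBA, DMAP, Et3N, CH2Cl2), which retains configuration, comes back to the route at 32.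

3. Step 21.
   - What may go wrong: the lactone acyl group may migrate to the freed C4 or C5 hydroxyl group (contraction to a γ- or δ-lactone). The freed (Z)-γ-hydroxy enoate may cyclise to a butenolide with loss of the ring alcohol while fluoride and acid are present.
   - Fallback (order of the end game changed, so that the (Z)-γ-hydroxy enoate never meets HF): it sets out from 32. HF·pyridine/pyridine removes all silyl groups at the alkyne stage, where the linear side chain cannot lactonise, and gives the tetraol ynoate F6. Neutral Lindlar semihydrogenation of F6 as the last step comes back to the route at 34.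

**Further compounds**
F1 | step 13 | 1-bromoethyl (1S,3S,4S,5R,6R)-1,3,5-trimethyl-2-oxo-4,5,6-tris(triethylsilyloxy)cyclohexane-1-carboxylate (bromide carbon undefined) | O=C1[C@@H](C)[C@H](O[Si](CC)(CC)CC)[C@@](C)(O[Si](CC)(CC)CC)[C@H](O[Si](CC)(CC)CC)[C@]1(C)C(=O)OC(C)Br
F2 | step 13 | 3a-hydroxy-3,4,6,7a-tetramethyl-5,6,7-tris(triethylsilyloxy)hexahydro-2-benzofuran-1(3H)-one (cis-fused, 3-methyl cis to 3a-OH) | O[C@@]12[C@@H](C)[C@H](O[Si](CC)(CC)CC)[C@@](C)(O[Si](CC)(CC)CC)[C@H](O[Si](CC)(CC)CC)[C@]1(C)C(=O)O[C@H]2C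
F3 | step 13 | 3-iodo-3,5,7,9-tetramethyl-4,5,6-tris(triethylsilyloxy)oxonane-2,8-dione (iodide carbon undefined) | O=C1[C@@H](C)[C@H](O[Si](CC)(CC)CC)[C@@](C)(O[Si](CC)(CC)CC)[C@H](O[Si](CC)(CC)CC)C(C)(I)C(=O)O[C@H]1C
F4 | step 19 | C7 triflate of 24 | FC(F)(F)S(=O)(=O)O[C@H]1[C@@H](C)[C@H](O[Si](CC)(CC)CC)[C@@](C)(O[Si](CC)(CC)CC)[C@H](O[Si](CC)(CC)CC)[C@H](C)C(=O)O[C@H]1C
F5 | step 19 | (3S,4R,5R,6S,7R,8R,9S)-8-hydroxy-3,5,7,9-tetramethyl-4,5,6-tris(triethylsilyloxy)oxonan-2-one | O[C@@H]1[C@@H](C)[C@H](O[Si](CC)(CC)CC)[C@@](C)(O[Si](CC)(CC)CC)[C@H](O[Si](CC)(CC)CC)[C@H](C)C(=O)O[C@H]1C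
F6 | step 21 | (3S,4R,5R,6S,7S,8R,9S)-4,5,6-trihydroxy-3,5,7,9-tetramethyl-2-oxooxonan-8-yl (R)-4-hydroxydec-2-ynoate | CCCCCC[C@@H](O)C#CC(=O)O[C@@H]1[C@@H](C)[C@H](O)[C@@](C)(O)[C@H](O)[C@H](C)C(=O)O[C@H]1C
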